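## Retrosynthetic overview
1. The macrocycle is the last ring formed. It closes at C8–C9 by an intramolecular B-alkyl Suzuki coupling of an (E)-vinyl iodide with a terminal alkene, and the 7E geometry is carried in the iodide.
2. The oxirane is the second ring. It comes from a catalyst-controlled Shi epoxidation of C3=C4, run while C7=C8 is still an electron-poor vinyl iodide, so the two alkenes do not compete.
3. The cis-α-methylene-γ-lactone is the first ring. An aqueous indium Barbier 2-(methoxycarbonyl)allylation with lactonisation joins a Z-allylic bromide (C1–C8, C15–C19) to an α-hydroxy aldehyde (C9–C14, C20) and sets C1 and C14.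
4. The west bromide comes from hepta-1,5-diyne by Zr-catalysed carboalumination/oxirane opening, hydrozirconation–iodination, vinylalumination and SN2′ bromination.
5. The east aldehyde comes from propargyl alcohol and allyl bromide by Z-reduction, Sharpless epoxidation, Me3Al opening (C12, C13) and selective primary oxidation.

Assumption: cembrane numbering is used (C1 lactone β-CH, C3/C4 oxirane, C7=C8, C12 Me, C13 OAc, C14 lactone O–CH). The SMILES reads as (1S,3R,4R,7E,12S,13R,14R), with a cis-fused lactone and an oxirane of E-alkene origin.

## Route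

**Step 1**
Reactants: 1 1-(trimethylsilyl)propyne; 2 1-bromobut-2-yne
Product: 3 trimethyl(hepta-1,5-diyn-1-yl)silane
Conditions: 1, n-BuLi, THF, −78 → −20 °C; then 2, −78 °C → rt
Reagents that add atoms: none
Why: Propargylic lithiation followed by SN2 alkylation of a primary propargylic bromide; the silyl group keeps the anion reacting at its propargyl terminus.

**Step 2**
Reactants: 3
Product: 4 hepta-1,5-diyne
Conditions: K2CO3, MeOH, rt (handled as a solution because it is volatile)
Reagents that add atoms: none
Why: Protodesilylation of the alkynylsilane; the internal methylalkyne is untouched.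

**Step 3**
Reactants: 4; 5 ethylene oxide
Product: 6 (E)-4-methylnon-3-en-7-yn-1-ol
Conditions: Me3Al, Cp2ZrCl2 (20 mol %), CH2Cl2, 0 °C → rt; concentrate; n-BuLi, hexane/THF, −78 → 0 °C; then 5, 0 °C → rt
Reagents that add atoms: trimethylaluminium C[Al](C)C; ethylene oxide C1CO1
Why: Negishi Zr-catalysed syn-methylalumination occurs only at the terminal alkyne and fixes the 3E alkene (C3=C4, C18); the derived alkenylalanate opens oxirane with retention to add C1–C2.

**Step 4**
Reactants: 6
Product: 7 (3E,7E)-8-iodo-4-methylnona-3,7-dien-1-ol
Conditions: Cp2Zr(H)Cl (3 equiv), THF, rt → 40 °C; then I2, 0 °C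
Reagents that add atoms: iodine II
Why: Syn-hydrozirconation under equilibrating conditions (excess Schwartz reagent) places Zr on the methyl-bearing carbon (about 9:1, minor regioisomer removed by chromatography). Iodinolysis with retention then gives the (E)-2-iodoalkene, and the trisubstituted alkene is inert.

**Step 5**
Reactants: 7
Product: 8 (3E,7E)-8-iodo-4-methylnona-3,7-dienal
Conditions: Dess–Martin periodinane, NaHCO3, CH2Cl2, 0 °C (used crude)
Reagents that add atoms: none
Why: This buffered, non-basic oxidation gives the β,γ-unsaturated aldehyde without conjugation.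

**Step 6**
Reactants: 8; 9 methyl propiolate
Product: 10 methyl (5E,9E)-3-hydroxy-10-iodo-6-methyl-2-methylideneundeca-5,9-dienoate (racemic carbinol)
Conditions: 9, DIBAL-H, NMO, THF, 0 °C; then 8, 0 °C → rt
Reagents that add atoms: methyl propiolate C#CC(=O)OC
Why: Vinylalumination ([α-(methoxycarbonyl)vinyl]aluminium addition) gives the Baylis–Hillman-type adduct without the amine base that would isomerise 8; the carbinol centre is erased in step 7.

**Step 7**
Reactants: 10
Product: 11 methyl (2Z,5E,9E)-2-(bromomethyl)-10-iodo-6-methylundeca-2,5,9-trienoate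
Conditions: NBS, Me2S, CH2Cl2, 0 °C → rt
Reagents that add atoms: N-bromosuccinimide O=C1CCC(=O)N1Br
Why: Corey–Kim-type activation followed by SN2′ displacement by bromide; allylic strain gives the Z-enoate (chain cis to CH2Br), and the isolated alkenes are not brominated.

**Step 8**
Reactants: 12 propargyl alcohol; 13 allyl bromide
Product: 14 hex-5-en-2-yn-1-ol
Conditions: CuI, K2CO3, NaI, DMF, rt
Reagents that add atoms: none
Why: Copper-acetylide allylation gives the skipped enyne.

**Step 9**
Reactants: 14
Product: 15 (2Z)-hexa-2,5-dien-1-ol
Conditions: H2 (1 atm), P-2 Ni (Ni(OAc)2/NaBH4), ethylenediamine, EtOH, rt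
Reagents that add atoms: none
Why: Syn semihydrogenation of the alkyne gives the Z-alkene; the poisoned catalyst spares the terminal alkene.

**Step 10**
Reactants: 15
Product: 16 [(2S,3R)-3-(prop-2-en-1-yl)oxiran-2-yl]methanol
Conditions: Ti(OiPr)4, L-(+)-DET, t-BuOOH, 4 Å MS, CH2Cl2, −20 °C
Reagents that add atoms: tert-butyl hydroperoxide CC(C)(C)OO
Why: Sharpless asymmetric epoxidation touches only the allylic-alcohol alkene; (+)-tartrate delivers oxygen to the face that gives 2S (the future C13), about 90 % ee for a Z-substrate.

**Step 11**
Reactants: 16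
Product: 17 (2R,3S)-3-methylhex-5-ene-1,2-diol
Conditions: Me3Al (3 equiv), hexane/CH2Cl2, 0 °C → rt
Reagents that add atoms: trimethylaluminium C[Al](C)C
Why: The aluminium-alkoxide-directed opening occurs at C3 of the 2,3-epoxy alcohol with clean inversion. Opening the cis-epoxide this way gives the syn C13-OH/C12-CH3 pair, i.e. 12S,13R.

**Step 12**
Reactants: 17
Product: 18 (2R,3S)-2-hydroxy-3-methylhex-5-enal
Conditions: TEMPO (10 mol %), NCS, Bu4NCl, CH2Cl2/aq. pH 8.6 buffer, 0 °C → rt (used crude)
Reagents that add atoms: none
Why: The oxoammonium oxidation is sterically selective for the primary carbinol of a primary/secondary diol and does not cleave the glycol. Any hydrate or dimer of 18 is acceptable in the next, aqueous step.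

**Step 13**
Reactants: 11; 18
Product: 19 (4S,5R)-5-[(1R,2S)-1-hydroxy-2-methylpent-4-en-1-yl]-4-[(2E,6E)-7-iodo-3-methylocta-2,6-dien-1-yl]-3-methylideneoxolan-2-one
Conditions: In powder, THF/H2O 1:1, rt; then cat. p-TsOH, CH2Cl2, rt
Reagents that add atoms: none
Why: This is an indium Barbier 2-(alkoxycarbonyl)allylation by γ-attack.
- The Z-allylindium reacts through a chair transition state to give the C1/C14 syn adduct, which becomes the cis-lactone (1S).
- Cram chelation of indium by the free C13-OH and the aldehyde gives the threo C13/C14 diol (14R).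
- The five-membered lactone closes on O14 with loss of MeOH, and the vinyl iodide and alkenes are inert.

**Step 14**
Reactants: 19
Product: 20 (1R,2S)-1-{(2R,3S)-3-[(2E,6E)-7-iodo-3-methylocta-2,6-dien-1-yl]-4-methylidene-5-oxooxolan-2-yl}-2-methylpent-4-en-1-yl acetate
Conditions: Ac2O, pyridine, DMAP, CH2Cl2, 0 °C → rt
Reagents that add atoms: acetic anhydride CC(=O)OC(C)=O
Why: Acylation of the only free hydroxyl installs the C13 acetate with retention and blocks translactonisation.

**Step 15**
Reactants: 20
Product: 21 the (3R,4R)-epoxide of 20, i.e. the lactone C4 substituent becomes {(2R,3R)-3-[(3E)-4-iodopent-3-en-1-yl]-3-methyloxiran-2-yl}methyl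
Conditions: D-fructose-derived Shi ketone (30 mol %), Oxone, K2CO3, Bu4NHSO4, MeCN/DMM–aq. borate/EDTA buffer, 0 °C
Reagents that add atoms: Oxone (KHSO5) [K+].[O-]S(=O)(=O)OO
Why: In the Shi epoxidation the electrophilic chiral dioxirane attacks only the electron-rich trisubstituted C3=C4. The iodoalkene, the acrylate-type methylene and the monosubstituted alkene are much slower. The spiro transition state of the D-fructose catalyst gives the (R,R)-epoxide of an E-trisubstituted alkene. The product derived from the minor enantiomer of 18 becomes a separable diastereomer.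

**Step 16**
Reactants: 21
Product: 22 eupalmerin acetate
Conditions: 9-BBN-H (1.3 equiv), THF, 0 °C → rt; then slow addition to PdCl2(dppf) (20 mol %), AsPh3, Cs2CO3, DMF/THF/H2O, about 2 mM, rt → 45 °C
Reagents that add atoms: none
Why: 9-BBN adds anti-Markovnikov to the monosubstituted alkene to give the C9 borane. Intramolecular B-alkyl Suzuki–Miyaura coupling with retention at the (E)-vinyl iodide then closes the 14-membered ring with 7E geometry. No stereocentre is formed or disturbed.

## Compound list
1 | 1-(trimethylsilyl)propyne | CC#C[Si](C)(C)C | starting material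
2 | 1-bromobut-2-yne | CC#CCBr | starting material
3 | trimethyl(hepta-1,5-diyn-1-yl)silane | CC#CCCC#C[Si](C)(C)C | intermediate
4 | hepta-1,5-diyne | CC#CCCC#C | intermediate
5 | ethylene oxide | C1CO1 | starting material
6 | (E)-4-methylnon-3-en-7-yn-1-ol | CC#CCC/C(C)=C/CCO | intermediate
7 | (3E,7E)-8-iodo-4-methylnona-3,7-dien-1-ol | OCC/C=C(\C)CC/C=C(\C)I | intermediate
8 | (3E,7E)-8-iodo-4-methylnona-3,7-dienal | O=CC/C=C(\C)CC/C=C(\C)I | intermediate
9 | methyl propiolate | C#CC(=O)OC | starting material
10 | methyl (5E,9E)-3-hydroxy-10-iodo-6-methyl-2-methylideneundeca-5,9-dienoate (racemic) | C=C(C(=O)OC)C(O)C/C=C(\C)CC/C=C(\C)I | intermediate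
11 | methyl (2Z,5E,9E)-2-(bromomethyl)-10-iodo-6-methylundeca-2,5,9-trienoate | COC(=O)/C(CBr)=C/C/C=C(\C)CC/C=C(\C)I | intermediate
12 | propargyl alcohol | C#CCO | starting material
13 | allyl bromide | C=CCBr | starting material
14 | hex-5-en-2-yn-1-ol | C=CCC#CCO | intermediate
15 | (2Z)-hexa-2,5-dien-1-ol | C=CC/C=C\CO | intermediate
16 | [(2S,3R)-3-allyloxiran-2-yl]methanol | OC[C@@H]1O[C@@H]1CC=C | intermediate
17 | (2R,3S)-3-methylhex-5-ene-1,2-diol | OC[C@H](O)[C@@H](C)CC=C | intermediate
18 | (2R,3S)-2-hydroxy-3-methylhex-5-enal | O=C[C@H](O)[C@@H](C)CC=C | intermediate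
19 | cis-hydroxy-α-methylene lactone (1S,12S,13R,14R) | C=C1C(=O)O[C@@H]([C@H](O)[C@@H](C)CC=C)[C@H]1C/C=C(\C)CC/C=C(\C)I | intermediate
20 | C13 acetate of 19 | C=C1C(=O)O[C@@H]([C@H](OC(C)=O)[C@@H](C)CC=C)[C@H]1C/C=C(\C)CC/C=C(\C)I | intermediate
21 | (3R,4R)-epoxide of 20 | C=C1C(=O)O[C@@H]([C@H](OC(C)=O)[C@@H](C)CC=C)[C@H]1C[C@H]2O[C@]2(C)CC/C=C(\C)I | intermediate
22 | eupalmerin acetate | C=C1C(=O)O[C@H]2[C@H](OC(C)=O)[C@@H](C)CCC/C(C)=C/CC[C@@]3(C)O[C@@H]3C[C@@H]12 | target

## Summary
Total steps: 16.
Longest linear sequence: 11 (steps 1–7, then 13–16).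

Three steps most likely to fail, each with a fallback:
1. **Step 16, macrocyclic B-alkyl Suzuki.**
   - Risk: 9-BBN or aqueous base may attack the α-methylene lactone, and the ring closure may be slow.
   - Fallback: swap the order of the two fragment unions.
     - Epoxidise silyl-protected 10 first.
     - Join it intermolecularly by B-alkyl Suzuki to bis-silylated 17.
     - Unmask the allylic bromide and the α-hydroxy aldehyde.
     - Close the ring at C1–C14 by an intramolecular In or CrCl2 Barbier allylation–lactonisation, so that the sensitive lactone is made last.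
2. **Step 13 (with step 12), chelation-controlled union.**
   - Risk: the α-hydroxy aldehyde is labile, and the syn,syn selectivity may be insufficient.
   - Fallback: replace substrate control by auxiliary control.
     - Run an Evans boron syn-aldol between the oxazolidinone imide of the C15 acid (7 homologated by one carbon) and the 2-O-PMB aldehyde.
     - Convert the imide carbon to a terminal alkyne.
     - Close the ring by Pd-catalysed cyclocarbonylation of the homopropargylic alcohol to the cis-α-methylene lactone.
     - Finish with DDQ and Ac2O.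
3. **Step 15, Shi epoxidation on the lactone acetate.**
   - Risk: the lactone and acetate are base-sensitive at pH about 10, and the diastereoselectivity may be incomplete.
   - Fallback: install the oxirane at the fragment stage. Epoxidise the silyl ether of 10, which has only one nucleophilic alkene and no lactone, then desilylate, carry out the SN2′ bromination, and carry the epoxide through the near-neutral indium coupling.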